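The trione ring (ring C; C1 ketone, C2 acetyl-bearing, C4 quaternary) is a linear seven-carbon 1,3,5,7-tetracarbonyl chain in disguise: C4, with its methyl and geranyl groups, sits between the C3 and C5 carbonyls, and the acetyl carbonyl is one chain terminus. Cutting the C1–C2 ring bond therefore gives an achiral bis(β-keto thioester) whose two arms are enantiotopic. A single Dieckmann closure on a chiral Mg(OTf)2/bis(oxazoline) template should rebuild ring C, decide the configuration of C4 by arm selection, and leave a thioester at the acetyl position. Methyl transfer to that thioester and a Mannich-base union with the butanoyl chromene (rings A and B) then complete the target.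

Key step: step 4

Remark: geranyl = (2E)-3,7-dimethylocta-2,6-dien-1-yl; every trione is drawn as one dienol tautomer, and in that drawing the quaternary carbon is R.
Assumption: the sense of induction of the bis(oxazoline) ligand cannot be predicted, so the ligand antipode that gives (R)-9 is to be used (both antipodes are sold).

Step 1
Reactants: 1 3-methylpentane-2,4-dione; 2 geranyl bromide
Product: 3 3-geranyl-3-methylpentane-2,4-dione
Conditions: K2CO3 (1.5 equiv), acetone, 55 °C
Reagents that add atoms: none
Why: C-alkylation of the potassium enolate of a 2-substituted 1,3-diketone with a primary allylic bromide (SN2) should give the quaternary dione with the E alkene untouched, and no stereocenter arises because the two acetyl groups are identical.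

Step 2
Reactants: 4 S-ethyl chlorothioformate; 5 sodium ethanethiolate
Product: 6 S,S-diethyl dithiocarbonate
Conditions: THF, 0 °C → rt
Reagents that add atoms: none
Why: Nucleophilic acyl substitution (addition–elimination of thiolate at the acyl chloride carbon) should give the symmetric dithiocarbonate, a thioacylating agent that can be used under equilibrating conditions.

Step 3
Reactants: 3 3-geranyl-3-methylpentane-2,4-dione; 6 S,S-diethyl dithiocarbonate (3 equiv)
Product: 8 S,S-diethyl 4-geranyl-4-methyl-3,5-dioxoheptanebis(thioate), via mono-thioester 7 (not isolated)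
Conditions: NaH (5 equiv), DME, 0 → 50 °C; then 1 M HCl, 0 °C; used without storage
Reagents that add atoms: none
Why: Twofold crossed Claisen condensation (the thio analogue of ketone carboxylation with a dialkyl carbonate and NaH) should acylate only the two methyl groups, since the quaternary carbon is not enolizable, and each β-keto thioester is withdrawn as its sodium enolate, which makes C-acylation the thermodynamic outcome and keeps both arms from closing until the acidic quench.

Step 4
Reactants: 8 S,S-diethyl 4-geranyl-4-methyl-3,5-dioxoheptanebis(thioate)
Product: 9 S-ethyl (3R)-3-geranyl-2,4-dihydroxy-3-methyl-6-oxocyclohexa-1,4-diene-1-carbothioate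
Conditions: Mg(OTf)2 (20 mol %), the appropriate enantiomer of Ph-box [2,2'-(propane-2,2-diyl)bis(4-phenyl-4,5-dihydrooxazole)] (22 mol %), N-methylmorpholine (1.1 equiv), 4 Å MS, CHCl3, 0 °C → rt; then 1 M HCl
Reagents that add atoms: none
Why: Proposed new method: the Mg(OTf)2–Ph-box complex (divalent magnesium) and N-methylmorpholine enolize one β-keto thioester arm as an O,O-chelate, its central carbon C2 (chain numbering of 8) adds to the thioester carbonyl C7 of the other arm, which is held on the same metal as a neutral 1,3-dicarbonyl, and the tetrahedral intermediate expels ethanethiolate to give the enolized trione. The closest known reaction types are the magnesium-templated Claisen (Dieckmann) cyclization of polyketo esters to acylphloroglucinols, the soft-enolization Claisen acylation of thioesters with MgBr2 and a tertiary amine, and the Mg(OTf)2/bis(oxazoline)/amine generation of chiral enolates from 1,3-dicarbonyl compounds. The one ring closes in a 6-(enolendo)-exo-trig mode and is the only ring within reach, since attack of C2 on the C5 ketone would give a four-membered ring. The stereocenter C4 is set not by a new bond at that carbon but by which enantiotopic arm acts as the nucleophile, and the controlling element is the C2-symmetric ligand: with the chain wrapped around magnesium through O1, O3, O5 and O7, the central O3–C3–C4–C5–O5 chelate ring should turn geranyl away from the oxazoline phenyl group and methyl toward it, so that the two arms are no longer equivalent. The step needs arm selectivity and C- over O-acylation (the alternative is an enol lactone): chelation ties up the enolate oxygen, the weak amine should not enolize the substrate appreciably without the metal, which keeps the racemic background low, and the quaternary carbon excludes aldol, dehydration and aromatization pathways. The product is a vinylogous acid held as its morpholinium salt, a weaker ligand than the substrate enolate, which should let the metal turn over, and its quaternary stereocenter cannot epimerize.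

Step 5
Reactants: 9 S-ethyl (3R)-3-geranyl-2,4-dihydroxy-3-methyl-6-oxocyclohexa-1,4-diene-1-carbothioate
Product: 12 (4R)-2-acetyl-4-geranyl-3,5-dihydroxy-4-methylcyclohexa-2,5-dien-1-one, via bis(trimethylsilyl) ether of the thioester 10 (not isolated), via bis(trimethylsilyl) ether of the methyl ketone 11 (not isolated)
Conditions: N,O-bis(trimethylsilyl)acetamide (BSA, 2.5 equiv), THF, rt; then MeZnI (3 equiv), PdCl2(PPh3)2 (10 mol %), toluene–THF, rt; then 1 M HCl
Reagents that add atoms: methylzinc iodide, C[Zn]I
Why: Fukuyama coupling, in which zerovalent palladium should insert into the acyl–S bond and accept methyl from zinc before reductive elimination to the methyl ketone, is run after both acidic enols have been masked in the flask as trimethylsilyl ethers so that the organozinc is not protonated and the thioester is not part of an enolate, the acidic work-up removes the silyl groups, and the quaternary stereocenter is not touched.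

Step 6
Reactants: 13 phloroglucinol; 14 butanoyl chloride
Product: 15 1-(2,4,6-trihydroxyphenyl)butan-1-one
Conditions: AlCl3 (3.5 equiv), PhNO2–CH2Cl2, 0 → 50 °C; then ice/HCl
Reagents that add atoms: none
Why: Friedel–Crafts C-acylation of the threefold symmetric, electron-rich ring should stop at the monoketone because the chelated acyl group deactivates the ring toward a second acylation.

Step 7
Reactants: 15 1-(2,4,6-trihydroxyphenyl)butan-1-one; 16 3-methylbut-2-enal (1.1 equiv)
Product: 18 1-(5,7-dihydroxy-2,2-dimethyl-2H-chromen-6-yl)butan-1-one, via ortho-quinone methide 17 (not isolated)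
Conditions: ethylenediammonium diacetate (10 mol %), toluene, 110 °C
Reagents that add atoms: none
Why: Amine-catalysed Knoevenagel-type condensation at a free ring carbon followed by oxa-6π electrocyclization should close the pyran through the non-chelated para oxygen, which places the butanoyl group at C6 between the two hydroxyls, and the 8-acyl isomer from closure through a chelated oxygen is the expected minor product and is removed by chromatography.

Step 8
Reactants: 18 1-(5,7-dihydroxy-2,2-dimethyl-2H-chromen-6-yl)butan-1-one
Product: 19 1-{8-[(dimethylamino)methyl]-5,7-dihydroxy-2,2-dimethyl-2H-chromen-6-yl}butan-1-one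
Conditions: 37% aq. CH2O (1.1 equiv), 40% aq. Me2NH (1.2 equiv), EtOH, 0 °C → rt
Reagents that add atoms: formaldehyde, C=O; dimethylamine, CNC
Why: Mannich reaction at C8, the only unsubstituted aromatic carbon and one flanked by a hydroxyl and the pyran oxygen, should give a single aminomethyl compound.

Step 9
Reactants: 12 (4R)-2-acetyl-4-geranyl-3,5-dihydroxy-4-methylcyclohexa-2,5-dien-1-one; 19 1-{8-[(dimethylamino)methyl]-5,7-dihydroxy-2,2-dimethyl-2H-chromen-6-yl}butan-1-one (1.1 equiv)
Product: 21 (4R)-2-acetyl-6-[(6-butanoyl-5,7-dihydroxy-2,2-dimethyl-2H-chromen-8-yl)methyl]-4-geranyl-3,5-dihydroxy-4-methylcyclohexa-2,5-dien-1-one (CNP0203748.1), via ortho-quinone methide 20 (not isolated)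
Conditions: toluene, 80 °C; then 0.5 M HCl wash
Reagents that add atoms: none
Why: Thermal loss of dimethylamine from the phenolic Mannich base, helped by protonation by the acidic trione, should give an ortho-quinone methide to which the only free enol carbon (C6) of 12 adds in a Michael reaction with rearomatization, and the quaternary stereocenter is remote and untouched.

Compound list
1 | 3-methylpentane-2,4-dione | CC(=O)C(C)C(C)=O | starting material
2 | geranyl bromide, (2E)-1-bromo-3,7-dimethylocta-2,6-diene | BrC/C=C(\C)CCC=C(C)C | starting material
3 | 3-geranyl-3-methylpentane-2,4-dione | CC(=O)C(C)(C/C=C(\C)CCC=C(C)C)C(C)=O | intermediate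
4 | S-ethyl chlorothioformate | CCSC(Cl)=O | starting material
5 | sodium ethanethiolate | CC[S-].[Na+] | starting material
6 | S,S-diethyl dithiocarbonate | CCSC(=O)SCC | intermediate
7 | S-ethyl 4-geranyl-4-methyl-3,5-dioxohexanethioate (racemic mono-thioester) | CCSC(=O)CC(=O)C(C)(C/C=C(\C)CCC=C(C)C)C(C)=O | intermediate (not isolated)
8 | S,S-diethyl 4-geranyl-4-methyl-3,5-dioxoheptanebis(thioate) (achiral) | CCSC(=O)CC(=O)C(C)(C/C=C(\C)CCC=C(C)C)C(=O)CC(=O)SCC | intermediate
9 | S-ethyl (3R)-3-geranyl-2,4-dihydroxy-3-methyl-6-oxocyclohexa-1,4-diene-1-carbothioate (dienol form of S-ethyl 3-geranyl-3-methyl-2,4,6-trioxocyclohexane-1-carbothioate) | C1=C(O)[C@@](C)(C/C=C(\C)CCC=C(C)C)C(O)=C(C(=O)SCC)C1=O | intermediate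
10 | S-ethyl (3R)-3-geranyl-3-methyl-6-oxo-2,4-bis(trimethylsilyloxy)cyclohexa-1,4-diene-1-carbothioate | C1=C(O[Si](C)(C)C)[C@@](C)(C/C=C(\C)CCC=C(C)C)C(O[Si](C)(C)C)=C(C(=O)SCC)C1=O | intermediate (not isolated)
11 | (4R)-2-acetyl-4-geranyl-4-methyl-3,5-bis(trimethylsilyloxy)cyclohexa-2,5-dien-1-one | C1=C(O[Si](C)(C)C)[C@@](C)(C/C=C(\C)CCC=C(C)C)C(O[Si](C)(C)C)=C(C(C)=O)C1=O | intermediate (not isolated)
12 | (4R)-2-acetyl-4-geranyl-3,5-dihydroxy-4-methylcyclohexa-2,5-dien-1-one | C1=C(O)[C@@](C)(C/C=C(\C)CCC=C(C)C)C(O)=C(C(C)=O)C1=O | intermediate
13 | phloroglucinol | Oc1cc(O)cc(O)c1 | starting material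
14 | butanoyl chloride | CCCC(Cl)=O | starting material
15 | 1-(2,4,6-trihydroxyphenyl)butan-1-one | CCCC(=O)c1c(O)cc(O)cc1O | intermediate
16 | 3-methylbut-2-enal | CC(C)=CC=O | starting material
17 | 4-butanoyl-3,5-dihydroxy-6-(3-methylbut-2-en-1-ylidene)cyclohexa-2,4-dien-1-one (ortho-quinone methide) | CCCC(=O)C1=C(O)C(=CC=C(C)C)C(=O)C=C1O | intermediate (not isolated)
18 | 1-(5,7-dihydroxy-2,2-dimethyl-2H-chromen-6-yl)butan-1-one | CCCC(=O)c1c(O)cc2OC(C)(C)C=Cc2c1O | intermediate
19 | 1-{8-[(dimethylamino)methyl]-5,7-dihydroxy-2,2-dimethyl-2H-chromen-6-yl}butan-1-one | CCCC(=O)c1c(O)c(CN(C)C)c2OC(C)(C)C=Cc2c1O | intermediate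
20 | 6-butanoyl-5-hydroxy-2,2-dimethyl-8-methylidene-2H-chromen-7(8H)-one (ortho-quinone methide) | CCCC(=O)C1=C(O)C2=C(OC(C)(C)C=C2)C(=C)C1=O | intermediate (not isolated)
21 | (4R)-2-acetyl-6-[(6-butanoyl-5,7-dihydroxy-2,2-dimethyl-2H-chromen-8-yl)methyl]-4-geranyl-3,5-dihydroxy-4-methylcyclohexa-2,5-dien-1-one (CNP0203748.1) | CCCC(=O)c1c(O)c2c(c(CC3=C(O)[C@@](C)(C/C=C(\C)CCC=C(C)C)C(O)=C(C(C)=O)C3=O)c1O)OC(C)(C)C=C2 | target

Total step count: 9. Longest linear sequence: 5 steps (steps 1, 3, 4, 5 and 9, from 1 and 2). The chromene branch is 4 steps (6, 7, 8, 9), and step 2 is a one-step side branch.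

Steps most likely to fail

Step 4. Three processes may defeat it:
- The ligand may read the difference between methyl and geranyl at C4 too weakly, so that both arms act as nucleophile and the product is close to racemic.
- The enolate oxygen may acylate instead of carbon, giving lactonization.
- The strongly chelating product may sequester magnesium; raising the complex to one equivalent would be the first remedy inside the step.

The fallback uses known chemistry, sets out from geranyl bromide 2 and comes back at 12, so that steps 1 to 5 are no longer needed. Purchased 1-(2,4,6-trihydroxy-3-methylphenyl)ethan-1-one (CC(=O)c1c(O)cc(O)c(C)c1O) is deprotonated with NaOMe in MeOH at 0 °C and C-geranylated with 2 at its methyl-bearing ring carbon (alkylative dearomatization). This should give racemic 2-acetyl-4-geranyl-3,5-dihydroxy-4-methylcyclohexa-2,5-dien-1-one F1 beside the aromatic ring-geranylated isomer, which is removed by chromatography. The racemic vinylogous acid is resolved by fractional crystallization with the appropriate 1-phenylethylamine enantiomer; the 1-phenylethylammonium salt of the R acid F2 is collected, and dilute HCl releases 12.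

Step 5. Oxidative addition into a hindered, electron-rich acyl–S bond may be slow, and the silyl enol ethers may be lost early, which would let the organozinc be consumed by protonolysis. The fallback sets out from 9 and comes back at 12 without any new compound (F0). It is a base-free, copper-mediated thioester–organostannane coupling of Liebeskind–Srogl type on unprotected 9: tetramethyltin, Pd2(dba)3, P(2-furyl)3, CuOP(O)Ph2 (copper diphenylphosphinate, monovalent copper), THF, 50 °C. Here the thiolate is pulled off by the thiophilic copper salt and no enol protection or basic organometal is involved.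

Step 3. The second thioacylation may stall, and the neutral bis(β-keto thioester) may close or fragment during quench and isolation. The fallback sets out from 3 and comes back at 8. Kinetic double deprotonation with LiN(iPr)2 (2.2 equiv, THF, −78 °C) is followed by thiocarboxylation of both enolates with carbonyl sulfide to dilithium 4-geranyl-4-methyl-3,5-dioxoheptanebis(thioate) F3, which is S-ethylated in the same flask with iodoethane. The C–C bond is then formed with a heterocumulene at low temperature and the thioester is completed by alkylation at sulfur.

Further compounds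
F1 | step 4 | racemic 2-acetyl-4-geranyl-3,5-dihydroxy-4-methylcyclohexa-2,5-dien-1-one | C1=C(O)C(C)(C/C=C(\C)CCC=C(C)C)C(O)=C(C(C)=O)C1=O
F2 | step 4 | 1-phenylethylammonium salt of (4R)-2-acetyl-4-geranyl-3,5-dihydroxy-4-methylcyclohexa-2,5-dien-1-one (the cation, a single enantiomer, is drawn without its configuration) | C1=C([O-])[C@@](C)(C/C=C(\C)CCC=C(C)C)C(O)=C(C(C)=O)C1=O.CC([NH3+])c1ccccc1
F0 | step 5 | none | none
F3 | step 3 | dilithium 4-geranyl-4-methyl-3,5-dioxoheptanebis(thioate) | [Li+].[Li+].[S-]C(=O)CC(=O)C(C)(C/C=C(\C)CCC=C(C)C)C(=O)CC([S-])=O
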